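**Plan**
- Retrosynthesis: the five-membered ring (C1, C2, C3, C3a, C7a) is opened at C2=C3 and the C1 oxygen is returned to C3; this turns the target into its isomer, the twofold-symmetric diarylethyne 16. Both C(sp)–C(aryl) bonds are then cut to two copies of iodoketone 11 plus a C2 unit, the diaryl ketone C–C bond to aldehyde 7 plus a 2,6-dimethoxyphenyl metal, and C–I and C–CHO back to phenol 1.
- Enabling feature: ring B (the aryl on C2) and ring A (the benzo ring at C3a/C7a) carry the same substituents in the same order (2,6-dimethoxybenzoyl carbon, OH, H, CH3, OCH3, one carbon), and C1(=O)–C2=C3 has the oxidation level of an alkyne carbon pair plus a ketone carbon.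
- Forward: one arene is formylated, protected, iodinated, arylated and oxidised to 11 (steps 1–5); two molecules of 11 are joined through ethyne (step 6); after acetal removal (step 7) the five-membered ring is closed last by oxygen transposition and aldol condensation (step 8).
- Stereochemistry: the target has no stereocentre; the carbinol centre of 10 and the two centres of aldol 18 are transient.

Key step: step 8

Assumption: 4-methoxy-3-methylphenol, 2-bromo-1,3-dimethoxybenzene and ethynyltrimethylsilane are bought; hindered rotation about the aryl–carbonyl and aryl–indenone bonds is not treated as a stereo-element, as the target structure defines none.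

Step 1
Reactants: 1 4-methoxy-3-methylphenol
Product: 2 2-hydroxy-5-methoxy-4-methylbenzaldehyde
Conditions: MgCl2, Et3N, (CH2O)n, MeCN, reflux
Reagents that add atoms: paraformaldehyde (formaldehyde unit), C=O
Why: Magnesium phenoxide-directed ortho-formylation (Casnati–Skattebøl reaction) should deliver the formyl group only ortho to the hydroxyl and at the ortho position not flanked by the methyl group, a second formaldehyde taking up the hydride.

Step 2
Reactants: 2 2-hydroxy-5-methoxy-4-methylbenzaldehyde
Product: 3 5-methoxy-2-(methoxymethoxy)-4-methylbenzaldehyde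
Conditions: MOMCl, i-Pr2NEt, CH2Cl2, 0 °C to rt
Reagents that add atoms: chloromethyl methyl ether (MOMCl), COCCl
Why: O-alkylation of the phenol gives an acetal that should survive the organolithium, Grignard, oxidation and coupling steps, leaves all methyl ethers distinguishable and comes off later with dilute acid.

Step 3
Reactants: 3 5-methoxy-2-(methoxymethoxy)-4-methylbenzaldehyde
Product: 7 2-iodo-3-methoxy-6-(methoxymethoxy)-4-methylbenzaldehyde, via lithium amino alkoxide 4 (not isolated), via ring-lithiated amino alkoxide 5 (not isolated), via iodinated amino alkoxide 6 (not isolated)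
Conditions: Me2NCH2CH2N(Me)Li, THF, −20 °C; n-BuLi (3 equiv), −20 °C; I2, −78 °C to rt; aq. Na2S2O3
Reagents that add atoms: iodine, II
Why: Directed ortho-metalation: the lithium α-amino alkoxide formed in the flask masks the aldehyde and, together with the neighbouring methoxyl, should direct n-BuLi to the only ring C–H lying between the two groups, iodine traps the aryllithium and aqueous work-up returns the aldehyde.

Step 4
Reactants: 7 2-iodo-3-methoxy-6-(methoxymethoxy)-4-methylbenzaldehyde; 8 2-bromo-1,3-dimethoxybenzene
Product: 10 (2,6-dimethoxyphenyl)[2-iodo-3-methoxy-6-(methoxymethoxy)-4-methylphenyl]methanol (racemic), via (2,6-dimethoxyphenyl)magnesium bromide 9 (not isolated)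
Conditions: 8, Mg, THF, reflux; then 7, 0 °C to rt; aq. NH4Cl
Reagents that add atoms: none
Why: Grignard addition to the aldehyde should be much faster than iodine–magnesium exchange with the aryl iodide at 0 °C; the new carbinol centre is formed racemic and is erased in step 5.

Step 5
Reactants: 10 (2,6-dimethoxyphenyl)[2-iodo-3-methoxy-6-(methoxymethoxy)-4-methylphenyl]methanol
Product: 11 (2,6-dimethoxyphenyl)[2-iodo-3-methoxy-6-(methoxymethoxy)-4-methylphenyl]methanone
Conditions: Dess–Martin periodinane, CH2Cl2, rt
Reagents that add atoms: none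
Why: Dess–Martin oxidation of a hindered diaryl carbinol to the diaryl ketone should proceed without touching the aryl iodide, the acetal or the methyl ethers.

Step 6
Reactants: 11 (2,6-dimethoxyphenyl)[2-iodo-3-methoxy-6-(methoxymethoxy)-4-methylphenyl]methanone (2 equiv); 12 ethynyltrimethylsilane (1 equiv per 2 equiv of 11)
Product: 15 1,2-bis[2-(2,6-dimethoxybenzoyl)-6-methoxy-3-(methoxymethoxy)-5-methylphenyl]ethyne, via silylalkyne 13 (not isolated), via terminal arylalkyne 14 (not isolated)
Conditions: PdCl2(PPh3)2 (6 mol %), CuI (10 mol %), DBU, H2O (0.4 equiv), MeCN, 60 °C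
Reagents that add atoms: none
Why: One-flask double Sonogashira coupling: the iodide should couple with 12, DBU and water then remove the silyl group, and the freed terminal alkyne couples with the second iodide, so that the measured half-equivalent of 12 gives the symmetric diarylethyne.

Step 7
Reactants: 15 1,2-bis[2-(2,6-dimethoxybenzoyl)-6-methoxy-3-(methoxymethoxy)-5-methylphenyl]ethyne
Product: 16 1,2-bis[2-(2,6-dimethoxybenzoyl)-3-hydroxy-6-methoxy-5-methylphenyl]ethyne
Conditions: 3 M HCl, MeOH/THF, 40 °C
Reagents that add atoms: none
Why: Acid-catalysed acetal exchange should remove both methoxymethyl groups as dimethoxymethane under conditions too mild to hydrate the diarylalkyne or cleave aryl methyl ethers.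

Step 8
Reactants: 16 1,2-bis[2-(2,6-dimethoxybenzoyl)-3-hydroxy-6-methoxy-5-methylphenyl]ethyne
Product: 19 acredinone A, via aryl benzyl triketone 17 (not isolated), via 3-hydroxyindanone aldol 18 (not isolated)
Conditions: Ph3PAuNTf2 (5 mol %), TfOH (20 mol %), H2O (5 equiv), 1,4-dioxane, 80 °C
Reagents that add atoms: none
Why: Proposed new method: the monovalent gold cation should activate the alkyne toward attack of an ortho ketone oxygen (5-exo-dig or 6-endo-dig), protodeauration and water addition with ring opening of the oxocarbenium ion should give the aryl benzyl ketone 17, and TfOH-catalysed enolisation, aldol addition of the benzylic carbon to the diaryl ketone ortho to the new acyl group (18) and loss of water should give the indenone, so that the net change is an isomerisation in which water only shuttles. The closest known reaction types are the carbonyl-assisted gold- or acid-catalysed hydration of 2-alkynylaryl ketones, the acid-mediated cyclodehydration of 2-acyl deoxybenzoins to 2,3-diarylindenones and the intramolecular alkyne–carbonyl metathesis; what is new is their union in one flask on a bis(2-aroylaryl)ethyne. The five-membered ring closes by a 5-(enolexo)-exo-trig aldol addition that forms the C2–C3 bond, the C1–C2 bond being the former triple bond. No stereocentre remains, since the two transient centres of 18 are lost on dehydration. The step needs control of the hydration regiochemistry and of which carbonyl group is attacked, and the twofold symmetry of 16 secures both: the two alkyne carbons and the two ketones are equivalent, so every hydration mode gives the same 17, and in 17 only one diaryl ketone can be reached through a five-membered transition state, while the other would need a four-membered ring and stays as the benzophenone of the target. Catalytic acid and excess water should keep the competing 2-benzopyrylium ion a reversible resting state.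

**Compound list**
1 | 4-methoxy-3-methylphenol | COc1ccc(O)cc1C | starting material
2 | 2-hydroxy-5-methoxy-4-methylbenzaldehyde | COc1cc(C=O)c(O)cc1C | intermediate
3 | 5-methoxy-2-(methoxymethoxy)-4-methylbenzaldehyde | COc1cc(C=O)c(OCOC)cc1C | intermediate
4 | lithium {[2-(dimethylamino)ethyl](methyl)amino}[5-methoxy-2-(methoxymethoxy)-4-methylphenyl]methanolate (formed in the flask) | COc1cc(C(O[Li])N(C)CCN(C)C)c(OCOC)cc1C | intermediate
5 | ring-lithiated amino alkoxide, lithium on the ring carbon between the carbinol carbon and the methoxyl (formed in the flask) | COc1c([Li])c(C(O[Li])N(C)CCN(C)C)c(OCOC)cc1C | intermediate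
6 | iodinated amino alkoxide, iodine in place of the ring lithium of 5 (formed in the flask) | COc1c(I)c(C(O[Li])N(C)CCN(C)C)c(OCOC)cc1C | intermediate
7 | 2-iodo-3-methoxy-6-(methoxymethoxy)-4-methylbenzaldehyde | COc1c(I)c(C=O)c(OCOC)cc1C | intermediate
8 | 2-bromo-1,3-dimethoxybenzene | COc1cccc(OC)c1Br | starting material
9 | (2,6-dimethoxyphenyl)magnesium bromide (formed in the flask) | COc1cccc(OC)c1[Mg]Br | intermediate
10 | (2,6-dimethoxyphenyl)[2-iodo-3-methoxy-6-(methoxymethoxy)-4-methylphenyl]methanol, racemic | COc1cccc(OC)c1C(O)c1c(I)c(OC)c(C)cc1OCOC | intermediate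
11 | (2,6-dimethoxyphenyl)[2-iodo-3-methoxy-6-(methoxymethoxy)-4-methylphenyl]methanone | COc1cccc(OC)c1C(=O)c1c(I)c(OC)c(C)cc1OCOC | intermediate
12 | ethynyltrimethylsilane | C#C[Si](C)(C)C | starting material
13 | (2,6-dimethoxyphenyl){3-methoxy-6-(methoxymethoxy)-4-methyl-2-[(trimethylsilyl)ethynyl]phenyl}methanone (formed in the flask) | COc1cccc(OC)c1C(=O)c1c(C#C[Si](C)(C)C)c(OC)c(C)cc1OCOC | intermediate
14 | (2,6-dimethoxyphenyl)[2-ethynyl-3-methoxy-6-(methoxymethoxy)-4-methylphenyl]methanone (formed in the flask) | COc1cccc(OC)c1C(=O)c1c(C#C)c(OC)c(C)cc1OCOC | intermediate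
15 | 1,2-bis[2-(2,6-dimethoxybenzoyl)-6-methoxy-3-(methoxymethoxy)-5-methylphenyl]ethyne | COc1cccc(OC)c1C(=O)c1c(C#Cc2c(OC)c(C)cc(OCOC)c2C(=O)c2c(OC)cccc2OC)c(OC)c(C)cc1OCOC | intermediate
16 | 1,2-bis[2-(2,6-dimethoxybenzoyl)-3-hydroxy-6-methoxy-5-methylphenyl]ethyne | COc1cccc(OC)c1C(=O)c1c(C#Cc2c(OC)c(C)cc(O)c2C(=O)c2c(OC)cccc2OC)c(OC)c(C)cc1O | intermediate
17 | 1,2-bis[2-(2,6-dimethoxybenzoyl)-3-hydroxy-6-methoxy-5-methylphenyl]ethan-1-one (formed in the flask) | COc1cccc(OC)c1C(=O)c1c(C(=O)Cc2c(OC)c(C)cc(O)c2C(=O)c2c(OC)cccc2OC)c(OC)c(C)cc1O | intermediate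
18 | 2-[2-(2,6-dimethoxybenzoyl)-3-hydroxy-6-methoxy-5-methylphenyl]-3-(2,6-dimethoxyphenyl)-3,4-dihydroxy-7-methoxy-6-methyl-2,3-dihydro-1H-inden-1-one, racemic mixture of diastereomers (formed in the flask) | COc1cccc(OC)c1C(=O)c1c(O)cc(C)c(OC)c1C1C(O)(c2c(OC)cccc2OC)c2c(O)cc(C)c(OC)c2C1=O | intermediate
19 | acredinone A, 2-[2-(2,6-dimethoxybenzoyl)-3-hydroxy-6-methoxy-5-methylphenyl]-3-(2,6-dimethoxyphenyl)-4-hydroxy-7-methoxy-6-methyl-1H-inden-1-one | COc1cccc(OC)c1C(=O)c1c(O)cc(C)c(OC)c1C1=C(c2c(OC)cccc2OC)c2c(O)cc(C)c(OC)c2C1=O | target

**Step count:** 8 steps in total; the longest linear sequence is 8 steps (1 to 19).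

**Steps most likely to fail**

Step 8 (proposed new method). The cascade may stall after hydration, with the material held as a 2-benzopyrylium ion or its hemiketal, because acid-catalysed aldol addition to the doubly ortho-substituted, hydrogen-bonded diaryl ketone is slow; prolonged heating of the free bisphenol in acid may then erode it. The fallback uses known chemistry, sets out from 15 and comes back at 19. Hydration and ring closure are separated, run on the protected series, and the ring is closed by enolate instead of enol chemistry. Compound 15 is hydrated with Ph3PAuNTf2 (5 mol %) in wet 1,4-dioxane at 60 °C without Brønsted acid, a carbonyl-assisted alkyne hydration that should give the isolable 1,2-bis[2-(2,6-dimethoxybenzoyl)-6-methoxy-3-(methoxymethoxy)-5-methylphenyl]ethan-1-one F1. KOH in EtOH at 50 °C should then effect the classical aldol cyclodehydration of a 2-acyl deoxybenzoin to 2-[2-(2,6-dimethoxybenzoyl)-6-methoxy-3-(methoxymethoxy)-5-methylphenyl]-3-(2,6-dimethoxyphenyl)-7-methoxy-4-(methoxymethoxy)-6-methyl-1H-inden-1-one F2; no phenoxide is present to deactivate the ketone or to displace a methoxyl group. Finally 3 M HCl in MeOH/THF at 40 °C removes both acetals and gives 19.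

Step 6. After the first coupling the hindered terminal arylalkyne may dimerise oxidatively (Glaser coupling) or fail to engage a second doubly ortho-substituted iodide, and the basic, wet medium may add to the ortho-aroyl alkyne. The fallback sets out from 11 and comes back at 15. A double Stille coupling with bis(tributylstannyl)ethyne (0.5 equiv), Pd(PPh3)4 (zerovalent palladium) in toluene at 100 °C should join the two iodides via tributyl{[2-(2,6-dimethoxybenzoyl)-6-methoxy-3-(methoxymethoxy)-5-methylphenyl]ethynyl}stannane F3, which forms and reacts on in the flask. No terminal alkyne, copper salt or base is present.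

Step 3. The ring lithiation may stay incomplete, butyllithium may add to the masked aldehyde, and iodine may oxidise the amino alkoxide instead of trapping the aryllithium. The fallback sets out from 1 and comes back at 15; it installs the alkyne before the ketone and uses no masked aldehyde.
- NBS in MeCN at 0 °C should brominate 1 at the free position ortho to the hydroxyl to give 2-bromo-4-methoxy-5-methylphenol F4.
- MOMCl and i-Pr2NEt give 1-bromo-5-methoxy-2-(methoxymethoxy)-4-methylbenzene F5.
- Inverse addition of F5 to commercial LDA in THF at −78 °C should remove the proton between bromine and methoxyl while keeping free bromide scarce (against halogen migration) and give [2-bromo-6-methoxy-3-(methoxymethoxy)-5-methylphenyl]lithium F6. Iodine converts it into 2-bromo-3-iodo-4-methoxy-1-(methoxymethoxy)-5-methylbenzene F7.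
- Iodide-selective double Sonogashira coupling with acetylene (PdCl2(PPh3)2, CuI, Et3N, THF, rt) should give, by way of 2-bromo-3-ethynyl-4-methoxy-1-(methoxymethoxy)-5-methylbenzene F8 formed in the flask, 1,2-bis[2-bromo-6-methoxy-3-(methoxymethoxy)-5-methylphenyl]ethyne F9.
- t-BuLi (4 equiv) in THF at −78 °C gives 1,2-bis[2-lithio-6-methoxy-3-(methoxymethoxy)-5-methylphenyl]ethyne F10, and acylation with 2,6-dimethoxybenzoyl chloride (2 equiv) should give 15; over-addition to the tetra-ortho-substituted ketone is not expected.

**Further compounds**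
F1 | step 8 | 1,2-bis[2-(2,6-dimethoxybenzoyl)-6-methoxy-3-(methoxymethoxy)-5-methylphenyl]ethan-1-one | COc1cccc(OC)c1C(=O)c1c(C(=O)Cc2c(OC)c(C)cc(OCOC)c2C(=O)c2c(OC)cccc2OC)c(OC)c(C)cc1OCOC
F2 | step 8 | 2-[2-(2,6-dimethoxybenzoyl)-6-methoxy-3-(methoxymethoxy)-5-methylphenyl]-3-(2,6-dimethoxyphenyl)-7-methoxy-4-(methoxymethoxy)-6-methyl-1H-inden-1-one | COc1cccc(OC)c1C(=O)c1c(OCOC)cc(C)c(OC)c1C1=C(c2c(OC)cccc2OC)c2c(OCOC)cc(C)c(OC)c2C1=O
F3 | step 6 | tributyl{[2-(2,6-dimethoxybenzoyl)-6-methoxy-3-(methoxymethoxy)-5-methylphenyl]ethynyl}stannane | CCCC[Sn](CCCC)(CCCC)C#Cc1c(OC)c(C)cc(OCOC)c1C(=O)c1c(OC)cccc1OC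
F4 | step 3 | 2-bromo-4-methoxy-5-methylphenol | COc1cc(Br)c(O)cc1C
F5 | step 3 | 1-bromo-5-methoxy-2-(methoxymethoxy)-4-methylbenzene | COc1cc(Br)c(OCOC)cc1C
F6 | step 3 | [2-bromo-6-methoxy-3-(methoxymethoxy)-5-methylphenyl]lithium | COc1c([Li])c(Br)c(OCOC)cc1C
F7 | step 3 | 2-bromo-3-iodo-4-methoxy-1-(methoxymethoxy)-5-methylbenzene | COc1c(I)c(Br)c(OCOC)cc1C
F8 | step 3 | 2-bromo-3-ethynyl-4-methoxy-1-(methoxymethoxy)-5-methylbenzene | COc1c(C#C)c(Br)c(OCOC)cc1C
F9 | step 3 | 1,2-bis[2-bromo-6-methoxy-3-(methoxymethoxy)-5-methylphenyl]ethyne | COc1c(C#Cc2c(OC)c(C)cc(OCOC)c2Br)c(Br)c(OCOC)cc1C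
F10 | step 3 | 1,2-bis[2-lithio-6-methoxy-3-(methoxymethoxy)-5-methylphenyl]ethyne | COc1c(C#Cc2c(OC)c(C)cc(OCOC)c2[Li])c([Li])c(OCOC)cc1C
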